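The synthesis rests on disconnecting O1–C2 and C3–C4 of the pyran ring fused to the A ring of the terminal (C4-methylene) flavan unit. Its 2,3-cis aryl/oxygen pair maps onto an o-quinone methide and a Z-styrylboronate, so one hetero-Diels–Alder reaction closes that ring, forms both bonds and sets C2 and C3, with boron standing in for the 3-hydroxyl. The precursor is a perbenzylated 4β→8 epicatechin trimer whose lowest C4 carries a 2-hydroxy-3-(hydroxymethyl)-4,6-bis(benzyloxy)phenyl group; it is assembled by known cationic C4 arylations on an end-group phenol that is ortho-formylated early and reduced last. Oxidation of C–B and global hydrogenolysis finish the route.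

Key step: step 11

Assumption: 3,5-bis(benzyloxy)phenol, 3,4-bis(benzyloxy)benzaldehyde and pinacolborane are taken as purchased; boronate 16 reads (2S,3R) by CIP only because boron ranks below carbon, its spatial arrangement being that of epicatechin.

Step 1
Reactants: 1 (−)-epicatechin
Product: 2 5,7,3',4'-tetra-O-benzyl-(−)-epicatechin
Conditions: BnBr (4.4 equiv), K2CO3, DMF, 0 °C → rt
Reagents that add atoms: benzyl bromide, BrCc1ccccc1
Why: Williamson etherification with carbonate alkylates only the four phenoxides, leaving the secondary 3-OH and both stereocentres untouched.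

Step 2
Reactants: 2 5,7,3',4'-tetra-O-benzyl-(−)-epicatechin
Product: 3 3,5,7,3',4'-penta-O-benzyl-(−)-epicatechin
Conditions: NaH, BnBr, Bu4NI (cat.), DMF, 0 °C → rt
Reagents that add atoms: benzyl bromide, BrCc1ccccc1
Why: Williamson etherification of the secondary alkoxide; with no free phenol left there is no pathway for epimerisation at C2.

Step 3
Reactants: 3 3,5,7,3',4'-penta-O-benzyl-(−)-epicatechin
Product: 4 4β-(2-ethoxyethoxy)-3,5,7,3',4'-penta-O-benzylepicatechin
Conditions: DDQ (2 equiv), 2-ethoxyethanol (5 equiv), CH2Cl2, rt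
Reagents that add atoms: 2-ethoxyethanol, CCOCCO
Why: DDQ benzylic oxidation abstracts hydride from the C4 methylene activated by the 5,7-dialkoxy A ring and the alcohol traps the cation trans to the 3-benzyloxy group; this centre is ionised again in the couplings, so its configuration is not critical.

Step 4
Reactants: 4 4β-(2-ethoxyethoxy)-3,5,7,3',4'-penta-O-benzylepicatechin, 5 3,5-bis(benzyloxy)phenol
Product: 6 4β-[2-hydroxy-4,6-bis(benzyloxy)phenyl]-3,5,7,3',4'-penta-O-benzylepicatechin
Conditions: 5 (4 equiv), TMSOTf (0.2 equiv), CH2Cl2, −78 → −40 °C, slow addition of 4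
Reagents that add atoms: none
Why: Friedel–Crafts alkylation of the phenol by the C4 benzylic cation, in which attack on the β face, anti to the 2-aryl and 3-benzyloxy groups, sets C4 as 3,4-trans; the two equivalent carbons ortho to the free OH should be preferred on steric and statistical grounds over the carbon between the two benzyloxy groups, and the excess of 5 outruns self-condensation of 4.

Step 5
Reactants: 6 4β-[2-hydroxy-4,6-bis(benzyloxy)phenyl]-3,5,7,3',4'-penta-O-benzylepicatechin
Product: 7 2-hydroxy-4,6-bis(benzyloxy)-3-(3,5,7,3',4'-penta-O-benzylepicatechin-4β-yl)benzaldehyde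
Conditions: MgCl2, Et3N, (CH2O)n, THF, reflux
Reagents that add atoms: paraformaldehyde (as formaldehyde), C=O
Why: Casnati–Skattebøl ortho-formylation, in which the magnesium phenoxide delivers formaldehyde to its only free ortho carbon and a second formaldehyde oxidises the benzylic alkoxide; the single phenol of the molecule therefore places the formyl group and no benzylated ring reacts.

Step 6
Reactants: 7 2-hydroxy-4,6-bis(benzyloxy)-3-(3,5,7,3',4'-penta-O-benzylepicatechin-4β-yl)benzaldehyde, 4 4β-(2-ethoxyethoxy)-3,5,7,3',4'-penta-O-benzylepicatechin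
Product: 8 dimer aldehyde (perbenzylated epicatechin-(4β→8)-epicatechin bonded through its lower C4β to C3 of 2-hydroxy-4,6-bis(benzyloxy)benzaldehyde)
Conditions: 7 (3 equiv, excess recovered), TMSOTf (0.2 equiv), CH2Cl2, −78 °C, slow addition of 4
Reagents that add atoms: none
Why: Friedel–Crafts interflavan coupling at C8 of the flavan A ring, the site preferred over C6 in 5,7-di-O-benzyl flavans, while the chelated formyl-bearing end ring is deactivated; attack anti to the 3-benzyloxy group sets the new C4 as β, and the excess of nucleophile holds back self-condensation of 4 and over-extension.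

Step 7
Reactants: 8 dimer aldehyde, 4 4β-(2-ethoxyethoxy)-3,5,7,3',4'-penta-O-benzylepicatechin
Product: 9 trimer aldehyde (perbenzylated epicatechin-(4β→8)-epicatechin-(4β→8)-epicatechin bonded through its lowest C4β to C3 of 2-hydroxy-4,6-bis(benzyloxy)benzaldehyde)
Conditions: 8 (3 equiv, excess recovered), TMSOTf (0.2 equiv), CH2Cl2, −78 °C, slow addition of 4
Reagents that add atoms: none
Why: The same Friedel–Crafts interflavan coupling at the free C8 of the top unit of 8, with the third C4 centre set β by attack anti to the neighbouring 3-benzyloxy group.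

Step 8
Reactants: 9 trimer aldehyde
Product: 10 trimer salicyl alcohol (2-hydroxy-4,6-bis(benzyloxy)benzyl alcohol carrying the perbenzylated trimer at C3)
Conditions: NaBH4, THF/MeOH, 0 °C; NaHCO3 work-up, used without chromatography
Reagents that add atoms: none
Why: Borohydride reduction of the aryl aldehyde at 0 °C should stop at the salicyl alcohol, which is kept away from acid and silica because it ionises easily.

Step 9
Reactants: 11 3,4-bis(benzyloxy)benzaldehyde
Product: 12 1,2-bis(benzyloxy)-4-ethynylbenzene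
Conditions: dimethyl (1-diazo-2-oxopropyl)phosphonate, K2CO3, MeOH/THF, rt
Reagents that add atoms: dimethyl (1-diazo-2-oxopropyl)phosphonate, COP(=O)(OC)C(=[N+]=[N-])C(C)=O
Why: Seyferth–Gilbert homologation in the Ohira–Bestmann variant turns the aryl aldehyde into the terminal alkyne under mild base that leaves benzyl ethers alone.

Step 10
Reactants: 12 1,2-bis(benzyloxy)-4-ethynylbenzene, 13 pinacolborane
Product: 14 (Z)-2-[2-(3,4-bis(benzyloxy)phenyl)ethenyl]-4,4,5,5-tetramethyl-1,3,2-dioxaborolane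
Conditions: [Rh(cod)Cl]2 (1.5 mol%), P(iPr)3 (6 mol%), Et3N, cyclohexane, rt, 12 in slight excess
Reagents that add atoms: none
Why: Rhodium-catalysed formal trans-hydroboration of a terminal alkyne through a rhodium vinylidene delivers the Z-alkenylboronate, with Et3N suppressing isomerisation to the E isomer.

Step 11
Reactants: 10 trimer salicyl alcohol, 14 (Z)-2-[2-(3,4-bis(benzyloxy)phenyl)ethenyl]-4,4,5,5-tetramethyl-1,3,2-dioxaborolane
Product: 16 perbenzylated tetramer with a pinacol boronate at C3 of the terminal unit (2,3-cis), via trimer-bearing o-quinone methide 15 (not isolated)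
Conditions: TRIP (10 mol%; whichever enantiomer proves to be the matched one, giving 16), 14 (4 equiv), 4 Å MS, CH2Cl2 (0.01 M in 10), −40 → 0 °C
Reagents that add atoms: none
Why: Proposed new method: the phosphoric acid dehydrates the doubly alkoxy-stabilised salicyl alcohol 10 to o-quinone methide 15, which stays hydrogen-bonded to the chiral phosphate through its carbonyl oxygen and acts as an electron-poor oxa-diene toward the electron-rich Z-styryl π bond of 14 in an inverse-demand hetero-Diels–Alder reaction. The closest known reaction type is the chiral-Brønsted-acid-catalysed [4+2] cycloaddition of in situ o-quinone methides with styrenes, which gives 2-arylchromans; a β-boryl Z-styrene and a substrate of this size have not been used. The pyran ring closes by suprafacial [4+2] cycloaddition (six-membered, C3–C4 bond leading and O1–C2 closing on the incipient benzylic centre), and the regiochemistry follows from the dienophile polarisation: the methide carbon bonds to the boron-bearing carbon so that charge develops at the carbon stabilised by the 4-benzyloxyphenyl ring and the β C–B bond. C2 and C3 are fixed relative to each other by the Z geometry of 14, which suprafacial addition turns into the 2,3-cis aryl/boron pair. Their sense relative to the trimer is controlled by the phosphate, which shields one face of the planar methide, together with the C4 stereocentre of the adjoining flavan unit next to O1; both catalyst antipodes are available, so the matched one can be chosen. The step needs cis and face selectivity plus chemoselectivity over alkenyl transfer from boron and self-condensation of 15, which the non-exchanging pinacol ester, the fast intramolecular O1–C2 closure, the excess of 14 and high dilution are meant to secure.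

Step 12
Reactants: 16 perbenzylated tetramer with a pinacol boronate at C3 of the terminal unit
Product: 17 nonadeca-O-benzyl tetramer (free 3-OH on the terminal unit)
Conditions: 30% H2O2, 2 M NaOH, THF, 0 °C
Reagents that add atoms: hydrogen peroxide, OO
Why: Boronate oxidation, in which hydroperoxide adds to boron and C3 migrates to oxygen with retention, converts the C–B bond into the 3-hydroxyl in the epicatechin configuration; every other group is a benzyl ether inert to basic peroxide.

Step 13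
Reactants: 17 nonadeca-O-benzyl tetramer
Product: 18 epicatechin-(4β→8)-epicatechin-(4β→8)-epicatechin-(4β→8)-epicatechin (the target)
Conditions: H2 (1 atm), Pd(OH)2/C, THF/MeOH/H2O, rt
Reagents that add atoms: none
Why: Catalytic hydrogenolysis should cleave all nineteen benzyl ethers under neutral conditions that touch neither the interflavan C4–C8 bonds nor any stereocentre.

Compound list

1 | (−)-epicatechin, (2R,3R)-2-(3,4-dihydroxyphenyl)chromane-3,5,7-triol | Oc1cc(O)c2c(c1)O[C@H](c1ccc(O)c(O)c1)[C@H](O)C2 | starting material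

2 | 5,7,3',4'-tetra-O-benzyl-(−)-epicatechin (3-OH free) | O(Cc3ccccc3)c1cc(OCc3ccccc3)c2c(c1)O[C@H](c1ccc(OCc3ccccc3)c(OCc3ccccc3)c1)[C@H](O)C2 | intermediate

3 | 3,5,7,3',4'-penta-O-benzyl-(−)-epicatechin | O(Cc3ccccc3)c1cc(OCc3ccccc3)c2c(c1)O[C@H](c1ccc(OCc3ccccc3)c(OCc3ccccc3)c1)[C@H](OCc3ccccc3)C2 | intermediate

4 | 4β-(2-ethoxyethoxy)-3,5,7,3',4'-penta-O-benzylepicatechin (C4 ether trans to 3-OBn) | O(Cc3ccccc3)c1cc(OCc3ccccc3)c2c(c1)O[C@H](c1ccc(OCc3ccccc3)c(OCc3ccccc3)c1)[C@H](OCc3ccccc3)[C@H]2OCCOCC | intermediate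

5 | 3,5-bis(benzyloxy)phenol | Oc1cc(OCc2ccccc2)cc(OCc2ccccc2)c1 | starting material

6 | 4β-[2-hydroxy-4,6-bis(benzyloxy)phenyl]-3,5,7,3',4'-penta-O-benzylepicatechin (aryl trans to 3-OBn) | O(Cc3ccccc3)c1cc(OCc3ccccc3)c2c(c1)O[C@H](c1ccc(OCc3ccccc3)c(OCc3ccccc3)c1)[C@H](OCc3ccccc3)[C@H]2c1c(OCc3ccccc3)cc(OCc3ccccc3)cc1O | intermediate

7 | 2-hydroxy-4,6-bis(benzyloxy)-3-(3,5,7,3',4'-penta-O-benzylepicatechin-4β-yl)benzaldehyde | O(Cc3ccccc3)c1cc(OCc3ccccc3)c2c(c1)O[C@H](c1ccc(OCc3ccccc3)c(OCc3ccccc3)c1)[C@H](OCc3ccccc3)[C@H]2c1c(OCc3ccccc3)cc(OCc3ccccc3)c(C=O)c1O | intermediate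

8 | dimer aldehyde: perbenzylated epicatechin-(4β→8)-epicatechin bonded through its lower C4β to C3 of 2-hydroxy-4,6-bis(benzyloxy)benzaldehyde | O(Cc3ccccc3)c1cc(OCc3ccccc3)c2c(c1)O[C@H](c1ccc(OCc3ccccc3)c(OCc3ccccc3)c1)[C@H](OCc3ccccc3)[C@H]2c1c(OCc3ccccc3)cc(OCc3ccccc3)c2c1O[C@H](c1ccc(OCc3ccccc3)c(OCc3ccccc3)c1)[C@H](OCc3ccccc3)[C@H]2c1c(OCc3ccccc3)cc(OCc3ccccc3)c(C=O)c1O | intermediate

9 | trimer aldehyde: perbenzylated epicatechin-(4β→8)-epicatechin-(4β→8)-epicatechin bonded through its lowest C4β to C3 of 2-hydroxy-4,6-bis(benzyloxy)benzaldehyde | O(Cc3ccccc3)c1cc(OCc3ccccc3)c2c(c1)O[C@H](c1ccc(OCc3ccccc3)c(OCc3ccccc3)c1)[C@H](OCc3ccccc3)[C@H]2c1c(OCc3ccccc3)cc(OCc3ccccc3)c2c1O[C@H](c1ccc(OCc3ccccc3)c(OCc3ccccc3)c1)[C@H](OCc3ccccc3)[C@H]2c1c(OCc3ccccc3)cc(OCc3ccccc3)c2c1O[C@H](c1ccc(OCc3ccccc3)c(OCc3ccccc3)c1)[C@H](OCc3ccccc3)[C@H]2c1c(OCc3ccccc3)cc(OCc3ccccc3)c(C=O)c1O | intermediate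

10 | trimer salicyl alcohol: 2-hydroxy-4,6-bis(benzyloxy)benzyl alcohol carrying the perbenzylated 4β→8 trimer (lowest C4β) at C3 | O(Cc3ccccc3)c1cc(OCc3ccccc3)c2c(c1)O[C@H](c1ccc(OCc3ccccc3)c(OCc3ccccc3)c1)[C@H](OCc3ccccc3)[C@H]2c1c(OCc3ccccc3)cc(OCc3ccccc3)c2c1O[C@H](c1ccc(OCc3ccccc3)c(OCc3ccccc3)c1)[C@H](OCc3ccccc3)[C@H]2c1c(OCc3ccccc3)cc(OCc3ccccc3)c2c1O[C@H](c1ccc(OCc3ccccc3)c(OCc3ccccc3)c1)[C@H](OCc3ccccc3)[C@H]2c1c(OCc3ccccc3)cc(OCc3ccccc3)c(CO)c1O | intermediate

11 | 3,4-bis(benzyloxy)benzaldehyde | O=Cc1ccc(OCc2ccccc2)c(OCc2ccccc2)c1 | starting material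

12 | 1,2-bis(benzyloxy)-4-ethynylbenzene | C#Cc1ccc(OCc2ccccc2)c(OCc2ccccc2)c1 | intermediate

13 | pinacolborane (4,4,5,5-tetramethyl-1,3,2-dioxaborolane) | CC1(C)OBOC1(C)C | starting material

14 | (Z)-2-[2-(3,4-bis(benzyloxy)phenyl)ethenyl]-4,4,5,5-tetramethyl-1,3,2-dioxaborolane | CC1(C)OB(/C=C\c2ccc(OCc3ccccc3)c(OCc3ccccc3)c2)OC1(C)C | intermediate

15 | trimer-bearing o-quinone methide: 3,5-bis(benzyloxy)-6-methylidenecyclohexa-2,4-dien-1-one carrying the perbenzylated trimer (lowest C4β) at C2 | O(Cc3ccccc3)c1cc(OCc3ccccc3)c2c(c1)O[C@H](c1ccc(OCc3ccccc3)c(OCc3ccccc3)c1)[C@H](OCc3ccccc3)[C@H]2c1c(OCc3ccccc3)cc(OCc3ccccc3)c2c1O[C@H](c1ccc(OCc3ccccc3)c(OCc3ccccc3)c1)[C@H](OCc3ccccc3)[C@H]2c1c(OCc3ccccc3)cc(OCc3ccccc3)c2c1O[C@H](c1ccc(OCc3ccccc3)c(OCc3ccccc3)c1)[C@H](OCc3ccccc3)[C@H]2C1=C(OCc3ccccc3)C=C(OCc3ccccc3)C(=C)C1=O | intermediate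

16 | perbenzylated 4β→8 tetramer whose terminal unit carries a pinacol boronate at C3, cis to the 2-aryl group (2S,3R by CIP, epicatechin-type arrangement) | O(Cc3ccccc3)c1cc(OCc3ccccc3)c2c(c1)O[C@H](c1ccc(OCc3ccccc3)c(OCc3ccccc3)c1)[C@H](OCc3ccccc3)[C@H]2c1c(OCc3ccccc3)cc(OCc3ccccc3)c2c1O[C@H](c1ccc(OCc3ccccc3)c(OCc3ccccc3)c1)[C@H](OCc3ccccc3)[C@H]2c1c(OCc3ccccc3)cc(OCc3ccccc3)c2c1O[C@H](c1ccc(OCc3ccccc3)c(OCc3ccccc3)c1)[C@H](OCc3ccccc3)[C@H]2c1c(OCc3ccccc3)cc(OCc3ccccc3)c2c1O[C@H](c1ccc(OCc3ccccc3)c(OCc3ccccc3)c1)[C@H](B3OC(C)(C)C(C)(C)O3)C2 | intermediate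

17 | nonadeca-O-benzyl derivative of the target tetramer (all phenols and the three upper 3-OH groups benzylated, terminal 3-OH free) | O(Cc3ccccc3)c1cc(OCc3ccccc3)c2c(c1)O[C@H](c1ccc(OCc3ccccc3)c(OCc3ccccc3)c1)[C@H](OCc3ccccc3)[C@H]2c1c(OCc3ccccc3)cc(OCc3ccccc3)c2c1O[C@H](c1ccc(OCc3ccccc3)c(OCc3ccccc3)c1)[C@H](OCc3ccccc3)[C@H]2c1c(OCc3ccccc3)cc(OCc3ccccc3)c2c1O[C@H](c1ccc(OCc3ccccc3)c(OCc3ccccc3)c1)[C@H](OCc3ccccc3)[C@H]2c1c(OCc3ccccc3)cc(OCc3ccccc3)c2c1O[C@H](c1ccc(OCc3ccccc3)c(OCc3ccccc3)c1)[C@H](O)C2 | intermediate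

18 | epicatechin-(4β→8)-epicatechin-(4β→8)-epicatechin-(4β→8)-epicatechin, the all-4β→8-linked (−)-epicatechin tetramer | Oc1cc(O)c2c(c1)O[C@H](c1ccc(O)c(O)c1)[C@H](O)[C@H]2c1c(O)cc(O)c2c1O[C@H](c1ccc(O)c(O)c1)[C@H](O)[C@H]2c1c(O)cc(O)c2c1O[C@H](c1ccc(O)c(O)c1)[C@H](O)[C@H]2c1c(O)cc(O)c2c1O[C@H](c1ccc(O)c(O)c1)[C@H](O)C2 | target

Total step count: 13. Longest linear sequence: 11 steps (steps 1–8, then 11–13); steps 9 and 10 form the two-step side branch to the dienophile.

Steps most likely to fail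

Step 11 (new method). The cycloaddition may run stepwise through a benzylic cation that rotates about C2–C3 before ring closure, eroding the cis relationship. The catalyst may fail to override the face preference imposed by the trimer. Boron may be lost through alkenyl transfer to the methide carbon, or the quinone methide may be consumed by Friedel–Crafts self-condensation. The fallback uses only the interflavan coupling already applied in steps 6 and 7; it sets out from 2 and 4 and returns to the route at 17. TMSOTf-promoted coupling of 4 with an excess of 2 (CH2Cl2, −78 °C) should give the nonabenzyl dimer with a free lower 3-OH F1, the C4 centre being set β by attack anti to the 3-benzyloxy group. A second coupling of F1 with 4 should give the tetradecabenzyl trimer with a free terminal 3-OH F2. A third coupling of F2 with 4 should give 17, which then enters step 13.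

Step 4. The cation may attack the carbon between the two benzyloxy groups (para to the hydroxyl) in competition with the ortho carbons, or arylate the phenol twice, giving regioisomer mixtures that step 5 cannot correct. The fallback removes the regiochemical choice by symmetry; it sets out from 4 and returns at 7, bypassing steps 4 and 5. Commercial 2,4,6-trihydroxybenzaldehyde, whose two free ring carbons are equivalent, is used in large excess with 4 and BF3·OEt2 (CH2Cl2/dioxane, 0 °C). This Friedel–Crafts alkylation should give 2,4,6-trihydroxy-3-(3,5,7,3',4'-penta-O-benzylepicatechin-4β-yl)benzaldehyde F3. Benzylation of F3 with BnBr (2.0 equiv) and K2CO3 in DMF should then alkylate the non-chelated 4-OH and the unhindered 6-OH. The 2-OH, chelated to the formyl group and flanked by the flavanyl substituent, should remain free, which gives 7.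

Step 7 (the same applies to step 6). Electrophile 4 may self-condense through its own free C8, and the product may be extended a second time, so that chain-length mixtures form and the valuable nucleophile is consumed. The fallback caps the electrophile; it sets out from 3 and returns at 9. NBS (CH2Cl2, −78 °C → rt) should brominate 3 at C8 to give 8-bromo-3,5,7,3',4'-penta-O-benzylepicatechin F4. DDQ with 2-ethoxyethanol should convert F4 into 8-bromo-4β-(2-ethoxyethoxy)-3,5,7,3',4'-penta-O-benzylepicatechin F5, which has no nucleophilic C8. TMSOTf coupling of F5 with 8 should give the 8-bromo trimer aldehyde F6 (9 with bromine at C8 of its top unit). Radical hydrodebromination of F6 (Bu3SnH, AIBN, toluene, 90 °C), which leaves benzyl ethers and the aldehyde intact, should give 9.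

Further compounds

F1 | step 11 | nonabenzyl dimer: 3,5,7,3',4'-penta-O-benzylepicatechin-(4β→8)-5,7,3',4'-tetra-O-benzylepicatechin (lower 3-OH free) | O(Cc3ccccc3)c1cc(OCc3ccccc3)c2c(c1)O[C@H](c1ccc(OCc3ccccc3)c(OCc3ccccc3)c1)[C@H](OCc3ccccc3)[C@H]2c1c(OCc3ccccc3)cc(OCc3ccccc3)c2c1O[C@H](c1ccc(OCc3ccccc3)c(OCc3ccccc3)c1)[C@H](O)C2

F2 | step 11 | tetradecabenzyl trimer: two penta-O-benzylepicatechin units and a terminal 5,7,3',4'-tetra-O-benzylepicatechin unit, 4β→8 linked (terminal 3-OH free) | O(Cc3ccccc3)c1cc(OCc3ccccc3)c2c(c1)O[C@H](c1ccc(OCc3ccccc3)c(OCc3ccccc3)c1)[C@H](OCc3ccccc3)[C@H]2c1c(OCc3ccccc3)cc(OCc3ccccc3)c2c1O[C@H](c1ccc(OCc3ccccc3)c(OCc3ccccc3)c1)[C@H](OCc3ccccc3)[C@H]2c1c(OCc3ccccc3)cc(OCc3ccccc3)c2c1O[C@H](c1ccc(OCc3ccccc3)c(OCc3ccccc3)c1)[C@H](O)C2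

F3 | step 4 | 2,4,6-trihydroxy-3-(3,5,7,3',4'-penta-O-benzylepicatechin-4β-yl)benzaldehyde | O(Cc3ccccc3)c1cc(OCc3ccccc3)c2c(c1)O[C@H](c1ccc(OCc3ccccc3)c(OCc3ccccc3)c1)[C@H](OCc3ccccc3)[C@H]2c1c(O)cc(O)c(C=O)c1O

F4 | step 7 | 8-bromo-3,5,7,3',4'-penta-O-benzylepicatechin | O(Cc3ccccc3)c1cc(OCc3ccccc3)c2c(c1Br)O[C@H](c1ccc(OCc3ccccc3)c(OCc3ccccc3)c1)[C@H](OCc3ccccc3)C2

F5 | step 7 | 8-bromo-4β-(2-ethoxyethoxy)-3,5,7,3',4'-penta-O-benzylepicatechin | O(Cc3ccccc3)c1cc(OCc3ccccc3)c2c(c1Br)O[C@H](c1ccc(OCc3ccccc3)c(OCc3ccccc3)c1)[C@H](OCc3ccccc3)[C@H]2OCCOCC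

F6 | step 7 | 8-bromo trimer aldehyde (9 with bromine at C8 of the top unit) | O(Cc3ccccc3)c1cc(OCc3ccccc3)c2c(c1Br)O[C@H](c1ccc(OCc3ccccc3)c(OCc3ccccc3)c1)[C@H](OCc3ccccc3)[C@H]2c1c(OCc3ccccc3)cc(OCc3ccccc3)c2c1O[C@H](c1ccc(OCc3ccccc3)c(OCc3ccccc3)c1)[C@H](OCc3ccccc3)[C@H]2c1c(OCc3ccccc3)cc(OCc3ccccc3)c2c1O[C@H](c1ccc(OCc3ccccc3)c(OCc3ccccc3)c1)[C@H](OCc3ccccc3)[C@H]2c1c(OCc3ccccc3)cc(OCc3ccccc3)c(C=O)c1O
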